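**Retrosynthetic overview**
1. The strategy rests on the C2=C3 double bond of the pyranone ring C. C2 is read as the carbonyl carbon of a 4-(benzyloxy)benzoate carried on O1, and C3 as the ylide carbon of a ring A phenacyl triphenylphosphorane; an intramolecular ester Wittig closes ring C, the only ring formed (rings A and B are bought in).
2. The C3 oxygen follows ring closure (C3 lithiation, borylation, oxidation, then O-methylation). The benzyl ethers on O5, O7 and O4' are removed last by neutral hydrogenolysis.
3. The ylide arm is cut at the aryl–CO bond: an ortho-iodophenol undergoes I/Mg exchange and is acylated with a chloroacetyl Weinreb amide, then PPh3 and base give the phosphorane.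
4. Ring A comes from symmetric 3,5-bis(benzyloxy)phenol. Para formylation, Wittig, conjugate reduction and MeMgBr place the hydroxy-isopentyl chain between the two benzyloxy groups; both ortho positions are then equivalent, which fixes the chain at C6.

Key step: step 9

Assumption: the side-chain tertiary alcohol lies next to two ring A oxygens and would ionise or close to a 2,2-dimethylchroman under acid, so once it is in place only basic, neutral or weakly acidic (NH4Cl, AcOH) conditions are used. For that reason the haloacetyl group is introduced through an aryl-magnesium and not by Friedel–Crafts acylation.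

**Step 1**
Reactants: 1 3,5-bis(benzyloxy)phenol
Product: 3 2,6-bis(benzyloxy)-4-hydroxybenzaldehyde, via aryl iminium chloride 2 (not isolated)
Conditions: POCl3, DMF, MeCN, 0 °C → rt; then H2O, 50 °C
Reagents that add atoms: N,N-dimethylformamide CN(C)C=O; water O
Why: Vilsmeier–Haack formylation of a phloroglucinol-type ring, in which the free hydroxyl is the strongest donor and the position para to it (between the two benzyloxy groups) should be formylated preferentially, the minor ortho-formyl isomer being removable by chromatography as the less polar, internally hydrogen-bonded aldehyde.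

**Step 2**
Reactants: 3 2,6-bis(benzyloxy)-4-hydroxybenzaldehyde; 4 methyl (triphenylphosphoranylidene)acetate
Product: 5 methyl (E)-3-[2,6-bis(benzyloxy)-4-hydroxyphenyl]prop-2-enoate
Conditions: toluene, 110 °C
Reagents that add atoms: none
Why: Wittig olefination with a stabilised ester ylide, which tolerates the free phenol and should give the (E)-cinnamate (the geometry is erased in step 3).

**Step 3**
Reactants: 5 methyl (E)-3-[2,6-bis(benzyloxy)-4-hydroxyphenyl]prop-2-enoate
Product: 6 methyl 3-[2,6-bis(benzyloxy)-4-hydroxyphenyl]propanoate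
Conditions: NaBH4, NiCl2·6H2O (cat.), MeOH–THF, 0 °C
Reagents that add atoms: none
Why: Nickel boride conjugate reduction saturates the cinnamate C=C while leaving the ester and the aryl benzyl ethers, which hydrogenation over palladium would cleave, untouched.

**Step 4**
Reactants: 6 methyl 3-[2,6-bis(benzyloxy)-4-hydroxyphenyl]propanoate
Product: 8 3,5-bis(benzyloxy)-4-(3-hydroxy-3-methylbutyl)phenol, via methyl ketone 7 (not isolated)
Conditions: MeMgBr (4 equiv), THF, 0 °C → rt; then aq. NH4Cl
Reagents that add atoms: methylmagnesium bromide C[Mg]Br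
Why: Grignard double addition to the ester through ketone 7 gives the tertiary alcohol, one further equivalent of MeMgBr being consumed by the phenol.

**Step 5**
Reactants: 8 3,5-bis(benzyloxy)-4-(3-hydroxy-3-methylbutyl)phenol
Product: 9 3,5-bis(benzyloxy)-4-(3-hydroxy-3-methylbutyl)-2-iodophenol
Conditions: NIS (1.0 equiv), MeCN, −20 °C, dark
Reagents that add atoms: N-iodosuccinimide O=C1CCC(=O)N1I
Why: Electrophilic aromatic iodination ortho to the free hydroxyl, where the two open ring positions are equivalent by symmetry, supplies a handle for acylation under basic conditions, since the acid of a direct Friedel–Crafts haloacetylation would ionise the tertiary alcohol.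

**Step 6**
Reactants: 9 3,5-bis(benzyloxy)-4-(3-hydroxy-3-methylbutyl)-2-iodophenol; 10 2-chloro-N-methoxy-N-methylacetamide
Product: 12 1-[2,4-bis(benzyloxy)-6-hydroxy-3-(3-hydroxy-3-methylbutyl)phenyl]-2-chloroethan-1-one, via arylmagnesium chloride 11 (not isolated)
Conditions: MeMgCl (2.1 equiv), THF, −30 °C; i-PrMgCl·LiCl (1.2 equiv), −30 °C → rt; 10 (2 equiv), 0 °C; then aq. NH4Cl, 0 °C
Reagents that add atoms: none
Why: Knochel-type iodine–magnesium exchange on the pre-formed magnesium phenoxide/alkoxide followed by Weinreb ketone synthesis with the chloroacetyl amide, whose chelated tetrahedral adduct prevents over-addition and releases the α-chloro ketone only on the mildly acidic quench.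

**Step 7**
Reactants: 12 1-[2,4-bis(benzyloxy)-6-hydroxy-3-(3-hydroxy-3-methylbutyl)phenyl]-2-chloroethan-1-one; 13 triphenylphosphine
Product: 15 1-[2,4-bis(benzyloxy)-6-hydroxy-3-(3-hydroxy-3-methylbutyl)phenyl]-2-(triphenylphosphoranylidene)ethan-1-one, via phosphonium chloride 14 (not isolated)
Conditions: PPh3, NaI (cat.), MeCN, 60 °C; then aq. Na2CO3, CH2Cl2, rt
Reagents that add atoms: none
Why: SN2 displacement of the primary α-chloro ketone by PPh3 (iodide-assisted, Finkelstein type) followed by deprotonation of the acidic phosphonium salt gives the keto-stabilised ylide, displacement at carbon being faster than cyclisation of the un-ionised phenol onto the CH2Cl group.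

**Step 8**
Reactants: 15 1-[2,4-bis(benzyloxy)-6-hydroxy-3-(3-hydroxy-3-methylbutyl)phenyl]-2-(triphenylphosphoranylidene)ethan-1-one; 16 4-(benzyloxy)benzoyl chloride
Product: 17 3,5-bis(benzyloxy)-4-(3-hydroxy-3-methylbutyl)-2-[2-(triphenylphosphoranylidene)acetyl]phenyl 4-(benzyloxy)benzoate
Conditions: Et3N, CH2Cl2, 0 °C
Reagents that add atoms: none
Why: Base-mediated O-acylation (esterification with an acyl chloride) of the phenol, whose phenoxide is much more nucleophilic than the delocalised ylide carbon or the hindered tertiary alcohol, at a temperature too low for the Wittig step.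

**Step 9**
Reactants: 17 3,5-bis(benzyloxy)-4-(3-hydroxy-3-methylbutyl)-2-[2-(triphenylphosphoranylidene)acetyl]phenyl 4-(benzyloxy)benzoate
Product: 19 5,7-bis(benzyloxy)-2-[4-(benzyloxy)phenyl]-6-(3-hydroxy-3-methylbutyl)-4H-chromen-4-one, via oxaphosphetane 18 (not isolated)
Conditions: toluene, 110 °C
Reagents that add atoms: none
Why: Intramolecular Wittig olefination of an ester: the keto-stabilised ylide carbon (future C3) adds to the neighbouring aryl ester carbonyl (future C2) to give oxaphosphetane 18, whose cycloreversion expels Ph3PO and leaves the C2=C3 bond. The closest known reaction type is the thermal cyclisation of ortho-acyloxyphenacylidene triphenylphosphoranes to chromones and flavones. Ring C closes in a 6-exo-trig mode, the ester carbonyl oxygen lying outside the forming pyranone before it leaves on phosphorus. No stereocentre remains, because the two sp3 carbons of 18 become the trigonal C2 and C3 of the product. The step needs olefination to outrun transfer of the aroyl group to the ylide carbon and cleavage of the ester; the ortho arrangement that holds ylide and ester together, the electrophilic aryl ester and the neutral, nucleophile-free medium should secure this, and the tertiary alcohol is a bystander under these conditions.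

**Step 10**
Reactants: 19 5,7-bis(benzyloxy)-2-[4-(benzyloxy)phenyl]-6-(3-hydroxy-3-methylbutyl)-4H-chromen-4-one
Product: 21 5,7-bis(benzyloxy)-2-[4-(benzyloxy)phenyl]-3-hydroxy-6-(3-hydroxy-3-methylbutyl)-4H-chromen-4-one, via dimethyl boronate 20 (not isolated)
Conditions: LiN(iPr)2 (3 equiv), THF, −78 °C; B(OMe)3, −78 °C → rt; then AcOH, 30% H2O2, 0 °C → rt
Reagents that add atoms: hydrogen peroxide OO
Why: Carbonyl-directed C3 lithiation of the flavone with LiN(iPr)2, borylation and oxidative C–B cleavage (the known flavone-to-flavonol sequence), with extra base to cover the tertiary alkoxide.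

**Step 11**
Reactants: 21 5,7-bis(benzyloxy)-2-[4-(benzyloxy)phenyl]-3-hydroxy-6-(3-hydroxy-3-methylbutyl)-4H-chromen-4-one
Product: 22 5,7-bis(benzyloxy)-2-[4-(benzyloxy)phenyl]-6-(3-hydroxy-3-methylbutyl)-3-methoxy-4H-chromen-4-one
Conditions: MeI, K2CO3, acetone, 50 °C
Reagents that add atoms: iodomethane CI
Why: Williamson O-methylation of the only acidic hydroxyl, the enolic 3-OH, the tertiary alcohol being inert to K2CO3/MeI.

**Step 12**
Reactants: 22 5,7-bis(benzyloxy)-2-[4-(benzyloxy)phenyl]-6-(3-hydroxy-3-methylbutyl)-3-methoxy-4H-chromen-4-one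
Product: 23 topazolin hydrate, 5,7-dihydroxy-6-(3-hydroxy-3-methylbutyl)-2-(4-hydroxyphenyl)-3-methoxy-4H-chromen-4-one
Conditions: H2 (1 atm), Pd/C, EtOAc–MeOH, rt
Reagents that add atoms: none
Why: Catalytic hydrogenolysis of the three aryl benzyl ethers under neutral conditions, which should leave the tetrasubstituted vinylogous-ester C2=C3 bond intact and avoid acid-promoted cyclisation of the tertiary alcohol onto O5 or O7.

**Compound list**
1 | 3,5-bis(benzyloxy)phenol | Oc1cc(OCc2ccccc2)cc(OCc2ccccc2)c1 | starting material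
2 | [2,6-bis(benzyloxy)-4-hydroxybenzylidene]dimethylammonium chloride | C[N+](C)=Cc1c(OCc2ccccc2)cc(O)cc1OCc1ccccc1.[Cl-] | intermediate
3 | 2,6-bis(benzyloxy)-4-hydroxybenzaldehyde | O=Cc1c(OCc2ccccc2)cc(O)cc1OCc1ccccc1 | intermediate
4 | methyl (triphenylphosphoranylidene)acetate | COC(=O)C=P(c1ccccc1)(c1ccccc1)c1ccccc1 | starting material
5 | methyl (E)-3-[2,6-bis(benzyloxy)-4-hydroxyphenyl]prop-2-enoate | COC(=O)/C=C/c1c(OCc2ccccc2)cc(O)cc1OCc1ccccc1 | intermediate
6 | methyl 3-[2,6-bis(benzyloxy)-4-hydroxyphenyl]propanoate | COC(=O)CCc1c(OCc2ccccc2)cc(O)cc1OCc1ccccc1 | intermediate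
7 | 4-[2,6-bis(benzyloxy)-4-hydroxyphenyl]butan-2-one | CC(=O)CCc1c(OCc2ccccc2)cc(O)cc1OCc1ccccc1 | intermediate
8 | 3,5-bis(benzyloxy)-4-(3-hydroxy-3-methylbutyl)phenol | CC(C)(O)CCc1c(OCc2ccccc2)cc(O)cc1OCc1ccccc1 | intermediate
9 | 3,5-bis(benzyloxy)-4-(3-hydroxy-3-methylbutyl)-2-iodophenol | CC(C)(O)CCc1c(OCc2ccccc2)cc(O)c(I)c1OCc1ccccc1 | intermediate
10 | 2-chloro-N-methoxy-N-methylacetamide | CON(C)C(=O)CCl | starting material
11 | arylmagnesium chloride from 9 (C2–MgCl, with the phenol and the tertiary alcohol as chloromagnesium alkoxides) | CC(C)(O[Mg]Cl)CCc1c(OCc2ccccc2)cc(O[Mg]Cl)c([Mg]Cl)c1OCc1ccccc1 | intermediate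
12 | 1-[2,4-bis(benzyloxy)-6-hydroxy-3-(3-hydroxy-3-methylbutyl)phenyl]-2-chloroethan-1-one | CC(C)(O)CCc1c(OCc2ccccc2)cc(O)c(C(=O)CCl)c1OCc1ccccc1 | intermediate
13 | triphenylphosphine | c1ccc(P(c2ccccc2)c2ccccc2)cc1 | starting material
14 | {2-[2,4-bis(benzyloxy)-6-hydroxy-3-(3-hydroxy-3-methylbutyl)phenyl]-2-oxoethyl}triphenylphosphonium chloride | CC(C)(O)CCc1c(OCc2ccccc2)cc(O)c(C(=O)C[P+](c2ccccc2)(c2ccccc2)c2ccccc2)c1OCc1ccccc1.[Cl-] | intermediate
15 | 1-[2,4-bis(benzyloxy)-6-hydroxy-3-(3-hydroxy-3-methylbutyl)phenyl]-2-(triphenylphosphoranylidene)ethan-1-one | CC(C)(O)CCc1c(OCc2ccccc2)cc(O)c(C(=O)C=P(c2ccccc2)(c2ccccc2)c2ccccc2)c1OCc1ccccc1 | intermediate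
16 | 4-(benzyloxy)benzoyl chloride | O=C(Cl)c1ccc(OCc2ccccc2)cc1 | starting material
17 | 3,5-bis(benzyloxy)-4-(3-hydroxy-3-methylbutyl)-2-[2-(triphenylphosphoranylidene)acetyl]phenyl 4-(benzyloxy)benzoate | CC(C)(O)CCc1c(OCc2ccccc2)cc(OC(=O)c2ccc(OCc3ccccc3)cc2)c(C(=O)C=P(c2ccccc2)(c2ccccc2)c2ccccc2)c1OCc1ccccc1 | intermediate
18 | oxaphosphetane adduct of 17 (four-membered C2–O–PPh3–C3 ring fused to the nascent chroman-4-one; transient, configuration at C2 and C3 not defined) | O=C1c2c(OCc3ccccc3)c(CCC(C)(C)O)c(OCc3ccccc3)cc2OC2(c3ccc(OCc4ccccc4)cc3)OP(c3ccccc3)(c3ccccc3)(c3ccccc3)C12 | intermediate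
19 | 5,7-bis(benzyloxy)-2-[4-(benzyloxy)phenyl]-6-(3-hydroxy-3-methylbutyl)-4H-chromen-4-one | O=c1cc(-c2ccc(OCc3ccccc3)cc2)oc2cc(OCc3ccccc3)c(CCC(C)(C)O)c(OCc3ccccc3)c12 | intermediate
20 | dimethyl {5,7-bis(benzyloxy)-2-[4-(benzyloxy)phenyl]-6-(3-hydroxy-3-methylbutyl)-4-oxo-4H-chromen-3-yl}boronate | COB(OC)c1c(-c2ccc(OCc3ccccc3)cc2)oc2cc(OCc3ccccc3)c(CCC(C)(C)O)c(OCc3ccccc3)c2c1=O | intermediate
21 | 5,7-bis(benzyloxy)-2-[4-(benzyloxy)phenyl]-3-hydroxy-6-(3-hydroxy-3-methylbutyl)-4H-chromen-4-one | O=c1c(O)c(-c2ccc(OCc3ccccc3)cc2)oc2cc(OCc3ccccc3)c(CCC(C)(C)O)c(OCc3ccccc3)c12 | intermediate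
22 | 5,7-bis(benzyloxy)-2-[4-(benzyloxy)phenyl]-6-(3-hydroxy-3-methylbutyl)-3-methoxy-4H-chromen-4-one | COc1c(-c2ccc(OCc3ccccc3)cc2)oc2cc(OCc3ccccc3)c(CCC(C)(C)O)c(OCc3ccccc3)c2c1=O | intermediate
23 | topazolin hydrate, 5,7-dihydroxy-6-(3-hydroxy-3-methylbutyl)-2-(4-hydroxyphenyl)-3-methoxy-4H-chromen-4-one (no stereocentre) | COc1c(-c2ccc(O)cc2)oc2cc(O)c(CCC(C)(C)O)c(O)c2c1=O | target

**Step count**
Total: 12 steps. Longest linear sequence: 12 steps, from 1 to 23.

**Steps most likely to fail**

Step 6. The iodine–magnesium exchange may stay incomplete on this electron-rich ring, the aryl-magnesium may be quenched by the acidic α-hydrogens of the amide instead of adding, and the product may close to a benzofuranone during the quench. The fallback installs the acyl arm by electrophilic substitution before the tertiary alcohol exists; it sets out from 6 and comes back at 15. Ester phenol 6 would be chloroacetylated ortho to the hydroxyl by a metal-free Friedel–Crafts acylation (ClCH2COCl in hexafluoro-2-propanol, rt, conditions that the ester chain tolerates and under which aryl benzyl ethers should persist) to give methyl 3-[2,6-bis(benzyloxy)-3-(chloroacetyl)-4-hydroxyphenyl]propanoate F1. PPh3 with NaI (cat.) in MeCN would then give {2-[2,4-bis(benzyloxy)-6-hydroxy-3-(3-methoxy-3-oxopropyl)phenyl]-2-oxoethyl}triphenylphosphonium chloride F2, and aq. Na2CO3 would convert it into methyl 3-{2,6-bis(benzyloxy)-4-hydroxy-3-[(triphenylphosphoranylidene)acetyl]phenyl}propanoate F3. Excess MeMgBr (THF, 0 °C) should then add only to the ester, because the ylide carbonyl is a phosphonium enolate and the phenol a magnesium phenoxide, and give 15.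

Step 9. Addition of the ylide to the ester may be slow, because the aroyl ylide is flanked by two ortho oxygens and twisted out of the ring plane, and the aroyl group may migrate from oxygen to the ylide carbon or be lost. The fallback forms ring C by chalcone cyclisation; it sets out from 15 and comes back at 19. Ylide 15 would undergo an intermolecular Wittig reaction with 4-(benzyloxy)benzaldehyde (toluene, 110 °C) to give (E)-1-[2,4-bis(benzyloxy)-6-hydroxy-3-(3-hydroxy-3-methylbutyl)phenyl]-3-[4-(benzyloxy)phenyl]prop-2-en-1-one F4. Oxidative cyclisation of this 2'-hydroxychalcone with I2 (cat.) in DMSO at 120 °C should give flavone 19.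

Step 10. Deprotonation at C3 may be incomplete next to the bulky 5-benzyloxy group, the amide base may add to the pyranone, and the boronate may protodeborylate before oxidation. The fallback oxidises the C2=C3 bond directly; it sets out from 19 and comes back at 21. Dimethyldioxirane (acetone–CH2Cl2, 0 °C) would epoxidise 19 to the racemic cis-fused 2,3-epoxide of 19 F5. Opening of the epoxide at C2 and loss of the C3 hydrogen on brief contact with silica gel or pyridinium p-toluenesulfonate (cat.) should give flavonol 21.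

**Further compounds**
F1 | step 6 | methyl 3-[2,6-bis(benzyloxy)-3-(chloroacetyl)-4-hydroxyphenyl]propanoate | COC(=O)CCc1c(OCc2ccccc2)cc(O)c(C(=O)CCl)c1OCc1ccccc1
F2 | step 6 | {2-[2,4-bis(benzyloxy)-6-hydroxy-3-(3-methoxy-3-oxopropyl)phenyl]-2-oxoethyl}triphenylphosphonium chloride | COC(=O)CCc1c(OCc2ccccc2)cc(O)c(C(=O)C[P+](c2ccccc2)(c2ccccc2)c2ccccc2)c1OCc1ccccc1.[Cl-]
F3 | step 6 | methyl 3-{2,6-bis(benzyloxy)-4-hydroxy-3-[(triphenylphosphoranylidene)acetyl]phenyl}propanoate | COC(=O)CCc1c(OCc2ccccc2)cc(O)c(C(=O)C=P(c2ccccc2)(c2ccccc2)c2ccccc2)c1OCc1ccccc1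
F4 | step 9 | (E)-1-[2,4-bis(benzyloxy)-6-hydroxy-3-(3-hydroxy-3-methylbutyl)phenyl]-3-[4-(benzyloxy)phenyl]prop-2-en-1-one | CC(C)(O)CCc1c(OCc2ccccc2)cc(O)c(C(=O)/C=C/c2ccc(OCc3ccccc3)cc2)c1OCc1ccccc1
F5 | step 10 | racemic cis-fused 2,3-epoxide of 19, 3,5-bis(benzyloxy)-1a-[4-(benzyloxy)phenyl]-4-(3-hydroxy-3-methylbutyl)-1a,7a-dihydro-7H-oxireno[2,3-b]chromen-7-one (one enantiomer drawn) | O=C1c2c(OCc3ccccc3)c(CCC(C)(C)O)c(OCc3ccccc3)cc2O[C@]2(c3ccc(OCc4ccccc4)cc3)O[C@H]12
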